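**Retrosynthetic overview**
1. Target 12 ⇐ tribenzyl ether 11 by hydrogenolysis; the three B-ring benzyl ethers are the only protecting groups in the route.
2. Key strategy: both A-ring methoxy groups are installed last on the intact flavone (11 ⇐ 10 ⇐ 9) by twofold C6/C8 bromination and double Cu-catalysed methoxylation, so no penta-oxygenated acetophenone is ever made.
3. C ring: 9 ⇐ phloroglucinol 6 + α-methoxy β-keto ester 5 by a one-step thermal Mentzer annulation (forms C4–C4a and O1–C2), in place of the usual Allan–Robinson or chalcone route; the symmetry of 6 removes any regiochemical question and 5 carries the 3-OMe.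
4. 5 ⇐ tri-O-benzylgallic acid 1 + methyl methoxyacetate 2 (crossed Claisen).
5. Ring order: B and A rings are bought, the C ring is closed in step 2, the A ring is oxygenated in steps 3–4, then deprotection.

Assumption: the target has no stereocentre or stereogenic axis, so it is achiral and "single enantiomer" needs no stereocontrol; all SMILES carry no stereo descriptors (5 and 8 are racemic at an enolisable carbon that becomes sp2 in step 2).

**Step 1**
Reactants: 1 tri-O-benzylgallic acid (3,4,5-tris(benzyloxy)benzoic acid); 2 methyl methoxyacetate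
Product: 5 methyl 2-methoxy-3-oxo-3-[3,4,5-tris(benzyloxy)phenyl]propanoate (racemic), via acid chloride 3 (not isolated), via lithium enolate 4 (not isolated)
Conditions: (COCl)2 (1.2 eq), cat. DMF, CH2Cl2, 0 °C → rt, evaporate; add to 4 [2 (2.2 eq), LiHMDS (2.2 eq), THF, −78 °C]; −78 → −20 °C; aq. HCl
Reagents that add atoms: none
Why: Crossed Claisen condensation (C-acylation of an ester lithium enolate by an aroyl chloride), in which the second equivalent of enolate deprotonates the more acidic β-keto ester and so prevents over-acylation; the new α-stereocentre is racemic and is lost in step 2.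

**Step 2**
Reactants: 5 methyl 2-methoxy-3-oxo-3-[3,4,5-tris(benzyloxy)phenyl]propanoate; 6 phloroglucinol (benzene-1,3,5-triol)
Product: 9 myricetin 3-methyl ether 3',4',5'-tribenzyl ether (5,7-dihydroxy-3-methoxy-2-[3,4,5-tris(benzyloxy)phenyl]-4H-chromen-4-one), via acylketene 7 (not isolated), via aryl 1,3-diketone 8 (not isolated)
Conditions: 6 (2 eq, anhydrous), neat melt (or Ph2O), 240 °C, N2 stream, 45 min (oil bath or microwave), MeOH distilled out
Reagents that add atoms: none
Why: Mentzer chromone synthesis, in which the β-keto ester loses methanol thermally to an acylketene that C-acylates the very nucleophilic, C3-symmetric phloroglucinol and the resulting o-hydroxyaryl 1,3-diketone cyclodehydrates, so only one regioisomer is possible and no stereocentre remains.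

**Step 3**
Reactants: 9 myricetin 3-methyl ether 3',4',5'-tribenzyl ether
Product: 10 dibromoflavone 6,8-dibromo-5,7-dihydroxy-3-methoxy-2-[3,4,5-tris(benzyloxy)phenyl]-4H-chromen-4-one
Conditions: NBS (2.05 eq), DMF, 0 °C → rt, dark, 1 h
Reagents that add atoms: N-bromosuccinimide, O=C1CCC(=O)N1Br
Why: Electrophilic aromatic bromination, because C6 and C8 are the only free positions of the phloroglucinol-type A ring and are each activated by two free OH groups, far beyond the ether-only B ring that is conjugated to the electron-poor pyranone; no stereocentre is formed.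

**Step 4**
Reactants: 10 dibromoflavone
Product: 11 tribenzyl ether of the target (5,7-dihydroxy-3,6,8-trimethoxy-2-[3,4,5-tris(benzyloxy)phenyl]-4H-chromen-4-one)
Conditions: NaOMe (30% in MeOH, 15 eq), CuBr (0.3 eq), DMF, 120 °C, N2, 4 h; then aq. HCl
Reagents that add atoms: sodium methoxide, C[O-].[Na+]
Why: Twofold copper-catalysed Ullmann-type methoxylation of the ortho-bromophenoxides, a reaction type known on 6,8-dibromo-5,7-dihydroxyflavones, with the diphenoxide protecting the pyranone from methoxide attack and the benzyl and 3-methyl ethers inert; no stereocentre is formed.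

**Step 5**
Reactants: 11 tribenzyl ether of the target
Product: 12 target 5,7-dihydroxy-3,6,8-trimethoxy-2-(3,4,5-trihydroxyphenyl)-4H-chromen-4-one
Conditions: H2 (1 atm), 10% Pd/C, THF–MeOH 1:1, rt; filter and concentrate under N2
Reagents that add atoms: none
Why: Catalytic hydrogenolysis of the three benzyl aryl ethers, which leaves the aryl methyl ethers and the fully substituted, conjugated C2=C3 bond of the flavone untouched; the product is achiral.

**Compound list**
1 | tri-O-benzylgallic acid (3,4,5-tris(benzyloxy)benzoic acid) | OC(=O)c1cc(OCc2ccccc2)c(OCc2ccccc2)c(OCc2ccccc2)c1 | starting material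
2 | methyl methoxyacetate | COCC(=O)OC | starting material
3 | 3,4,5-tris(benzyloxy)benzoyl chloride (formed in situ) | ClC(=O)c1cc(OCc2ccccc2)c(OCc2ccccc2)c(OCc2ccccc2)c1 | intermediate
4 | lithium enolate of methyl methoxyacetate (lithium 1,2-dimethoxyethenolate, formed in situ) | [Li+].COC=C([O-])OC | intermediate
5 | methyl 2-methoxy-3-oxo-3-[3,4,5-tris(benzyloxy)phenyl]propanoate (racemic) | COC(=O)C(OC)C(=O)c1cc(OCc2ccccc2)c(OCc2ccccc2)c(OCc2ccccc2)c1 | intermediate
6 | phloroglucinol (benzene-1,3,5-triol) | Oc1cc(O)cc(O)c1 | starting material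
7 | 2-methoxy-2-[3,4,5-tris(benzyloxy)benzoyl]ketene (formed in situ) | COC(=C=O)C(=O)c1cc(OCc2ccccc2)c(OCc2ccccc2)c(OCc2ccccc2)c1 | intermediate
8 | 2-methoxy-1-(2,4,6-trihydroxyphenyl)-3-[3,4,5-tris(benzyloxy)phenyl]propane-1,3-dione (racemic, formed in situ) | COC(C(=O)c1c(O)cc(O)cc1O)C(=O)c1cc(OCc2ccccc2)c(OCc2ccccc2)c(OCc2ccccc2)c1 | intermediate
9 | 5,7-dihydroxy-3-methoxy-2-[3,4,5-tris(benzyloxy)phenyl]-4H-chromen-4-one | COc1c(-c2cc(OCc3ccccc3)c(OCc3ccccc3)c(OCc3ccccc3)c2)oc2cc(O)cc(O)c2c1=O | intermediate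
10 | 6,8-dibromo-5,7-dihydroxy-3-methoxy-2-[3,4,5-tris(benzyloxy)phenyl]-4H-chromen-4-one | COc1c(-c2cc(OCc3ccccc3)c(OCc3ccccc3)c(OCc3ccccc3)c2)oc2c(Br)c(O)c(Br)c(O)c2c1=O | intermediate
11 | 5,7-dihydroxy-3,6,8-trimethoxy-2-[3,4,5-tris(benzyloxy)phenyl]-4H-chromen-4-one | COc1c(-c2cc(OCc3ccccc3)c(OCc3ccccc3)c(OCc3ccccc3)c2)oc2c(OC)c(O)c(OC)c(O)c2c1=O | intermediate
12 | 5,7,3',4',5'-pentahydroxy-3,6,8-trimethoxyflavone (5,7-dihydroxy-3,6,8-trimethoxy-2-(3,4,5-trihydroxyphenyl)-4H-chromen-4-one) | COc1c(O)c(OC)c2oc(-c3cc(O)c(O)c(O)c3)c(OC)c(=O)c2c1O | target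

**Step count**
Total step count: 5. Longest linear sequence: 5 steps (1 → 5 → 9 → 10 → 11 → 12).

**Three steps most likely to fail**

Step 2 (Mentzer annulation) is the riskiest. At 240 °C the benzyl ethers may migrate, and the α-methoxy keto ester may give some Pechmann-type coumarin or decompose. The fallback sets out from 6 and 1 and comes back at 9. Phloroglucinol 6 and methoxyacetonitrile (ZnCl2, HCl gas, Et2O, 0 °C; Hoesch reaction) give 2-methoxy-1-(2,4,6-trihydroxyphenyl)ethan-1-iminium chloride F1, which boiling water hydrolyses to 2-methoxy-1-(2,4,6-trihydroxyphenyl)ethanone F2. Acid 1 is dehydrated with DCC (0.5 eq, CH2Cl2) to 3,4,5-tris(benzyloxy)benzoic anhydride F3. Allan–Robinson condensation of F2 with excess F3 (Et3N, 160 °C) gives 5-hydroxy-3-methoxy-4-oxo-2-[3,4,5-tris(benzyloxy)phenyl]-4H-chromen-7-yl 3,4,5-tris(benzyloxy)benzoate F4, and KOH in aqueous EtOH cleaves the 7-O-ester to return 9.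

Step 4 (double Ullmann methoxylation) is second. On the free diphenoxide it may stall after one exchange or give hydrodebromination. The fallback sets out from 10 and comes back at 12. The two phenols are capped (BnBr, K2CO3, DMF, 60 °C) to give 5,7-bis(benzyloxy)-6,8-dibromo-3-methoxy-2-[3,4,5-tris(benzyloxy)phenyl]-4H-chromen-4-one F7. The C–O bonds are then made by Pd-catalysed coupling with methanol (tBuBrettPhos Pd G3, Cs2CO3, toluene, 80 °C) to give 5,7-bis(benzyloxy)-3,6,8-trimethoxy-2-[3,4,5-tris(benzyloxy)phenyl]-4H-chromen-4-one F8. Hydrogenolysis (H2, Pd/C) removes all five benzyl groups and gives 12 directly.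

Step 3 (late-stage dibromination) is third. The tris(benzyloxy)phenyl ring could compete for bromine, or mono- and dibromo mixtures could result. The fallback sets out from 6 and 1 and comes back at 10, brominating ring A before ring B exists. 6 is taken as above through 2-methoxy-1-(2,4,6-trihydroxyphenyl)ethan-1-iminium chloride F1 to 2-methoxy-1-(2,4,6-trihydroxyphenyl)ethanone F2. NBS (2 eq, THF, 0 °C) fills its only two free ring positions to give 1-(3,5-dibromo-2,4,6-trihydroxyphenyl)-2-methoxyethanone F5. Allan–Robinson condensation with 3,4,5-tris(benzyloxy)benzoic anhydride F3 (Et3N, 160 °C) gives 6,8-dibromo-5-hydroxy-3-methoxy-4-oxo-2-[3,4,5-tris(benzyloxy)phenyl]-4H-chromen-7-yl 3,4,5-tris(benzyloxy)benzoate F6, and KOH in aqueous EtOH releases 10.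

**Further compounds**
F1 | step 2 | 2-methoxy-1-(2,4,6-trihydroxyphenyl)ethan-1-iminium chloride | COCC(=[NH2+])c1c(O)cc(O)cc1O.[Cl-]
F2 | step 2 | 2-methoxy-1-(2,4,6-trihydroxyphenyl)ethanone | COCC(=O)c1c(O)cc(O)cc1O
F3 | step 2 | 3,4,5-tris(benzyloxy)benzoic anhydride | O=C(OC(=O)c1cc(OCc2ccccc2)c(OCc2ccccc2)c(OCc2ccccc2)c1)c1cc(OCc2ccccc2)c(OCc2ccccc2)c(OCc2ccccc2)c1
F4 | step 2 | 5-hydroxy-3-methoxy-4-oxo-2-[3,4,5-tris(benzyloxy)phenyl]-4H-chromen-7-yl 3,4,5-tris(benzyloxy)benzoate | COc1c(-c2cc(OCc3ccccc3)c(OCc3ccccc3)c(OCc3ccccc3)c2)oc2cc(OC(=O)c3cc(OCc4ccccc4)c(OCc4ccccc4)c(OCc4ccccc4)c3)cc(O)c2c1=O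
F5 | step 3 | 1-(3,5-dibromo-2,4,6-trihydroxyphenyl)-2-methoxyethanone | COCC(=O)c1c(O)c(Br)c(O)c(Br)c1O
F6 | step 3 | 6,8-dibromo-5-hydroxy-3-methoxy-4-oxo-2-[3,4,5-tris(benzyloxy)phenyl]-4H-chromen-7-yl 3,4,5-tris(benzyloxy)benzoate | COc1c(-c2cc(OCc3ccccc3)c(OCc3ccccc3)c(OCc3ccccc3)c2)oc2c(Br)c(OC(=O)c3cc(OCc4ccccc4)c(OCc4ccccc4)c(OCc4ccccc4)c3)c(Br)c(O)c2c1=O
F7 | step 4 | 5,7-bis(benzyloxy)-6,8-dibromo-3-methoxy-2-[3,4,5-tris(benzyloxy)phenyl]-4H-chromen-4-one | COc1c(-c2cc(OCc3ccccc3)c(OCc3ccccc3)c(OCc3ccccc3)c2)oc2c(Br)c(OCc3ccccc3)c(Br)c(OCc3ccccc3)c2c1=O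
F8 | step 4 | 5,7-bis(benzyloxy)-3,6,8-trimethoxy-2-[3,4,5-tris(benzyloxy)phenyl]-4H-chromen-4-one | COc1c(-c2cc(OCc3ccccc3)c(OCc3ccccc3)c(OCc3ccccc3)c2)oc2c(OC)c(OCc3ccccc3)c(OC)c(OCc3ccccc3)c2c1=O
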